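## Retrosynthetic overview

1. Oxirane ring last: peracid epoxidation of the strained (E)-ring alkene of the diacetate. Before that, the side chain comes from opening a C12–C13 oxirane (C12 aldehyde + sulfur ylide) with a (Z)-alkenylmagnesium reagent.
2. Four-membered ring second: C10–C11 by 4-exo-tet alkylation of a C12 ester enolate on a C10 bromide, which also creates the quaternary C11.
3. Nine-membered ring first: C1–C9 by an auxiliary-controlled intramolecular Hosomi–Sakurai conjugate addition of an allylsilane to an N-enoyl oxazolidinone. The C8 exocyclic methylene appears in the same step.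
4. These two C–C bonds are the ones a caryophyllene-type cyclase makes from the farnesyl chain (C2–C10 and C1–C11). Here they are closed from an acyclic (E,E)-C15 chain with inverted polarity and in reverse order, because the C12 carbonyl makes the 10,11-alkene the electrophile.
5. Acyclic precursor: a C15 terpenoid alcohol, C-silylated at its C3 methyl group (dianion) and cross-metathesised at the terminal isopropylidene with a chiral acrylimide. The C11 methyl is added by enolate methylation.

Assumption: ring atoms are numbered as in caryophyllane/xeniaphyllane (C1/C9 ring fusion, C4=C5 ring alkene, C8 exocyclic methylene, C10 cyclobutane CH2, C11 quaternary carbon, C12 carbinol carbon); the given SMILES is read as the (1S,4S,5S,9R,11S,12S)-isomer with a (Z) side-chain alkene.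

## Route

Step 1
Reactants: 1 (2E,6E)-farnesol
Product: 3 triethyl{[(2Z,6E)-7,11-dimethyl-3-[(triethylsilyl)methyl]dodeca-2,6,10-trien-1-yl]oxy}silane, via dilithio dianion 2 (not isolated)
Conditions: n-BuLi (2.4 equiv), TMEDA, Et2O, 0 °C to rt; then Et3SiCl (2.6 equiv), −78 °C to rt
Reagents that add atoms: chlorotriethylsilane CC[Si](CC)(CC)Cl
Why: Alkoxide-directed allylic lithiation (the dianion chemistry used to make 2-(trimethylsilylmethyl)allyl alcohol) removes a proton from the C3 methyl group, which lies cis to CH2OLi in the (2E)-alcohol, and both the allyllithium carbon and the alkoxide are silylated; the double-bond geometry is kept and no stereocentre is formed.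

Step 2
Reactants: 4 (S)-4-benzyloxazolidin-2-one; 5 acryloyl chloride
Product: 6 (S)-3-acryloyl-4-benzyloxazolidin-2-one
Conditions: Et3N, LiCl, THF, −20 °C to rt
Reagents that add atoms: none
Why: LiCl/Et3N-mediated N-acylation of the oxazolidinone under mild conditions that avoid acrylate polymerisation; the auxiliary stereocentre is untouched.

Step 3
Reactants: 3 triethyl{[(2Z,6E)-7,11-dimethyl-3-[(triethylsilyl)methyl]dodeca-2,6,10-trien-1-yl]oxy}silane; 6 (S)-3-acryloyl-4-benzyloxazolidin-2-one
Product: 7 (S)-4-benzyl-3-[(2E,6E,10Z)-6-methyl-12-[(triethylsilyl)oxy]-10-[(triethylsilyl)methyl]dodeca-2,6,10-trienoyl]oxazolidin-2-one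
Conditions: second-generation Hoveyda–Grubbs catalyst (5 mol%), 6 (2 equiv), CH2Cl2, 40 °C
Reagents that add atoms: none
Why: Olefin cross-metathesis in which only the unhindered terminal isopropylidene group of 3 engages the ruthenium carbene, so exchange with the acrylimide (loss of isobutene) gives the (E)-enoyl imide under thermodynamic control.

Step 4
Reactants: 7 (S)-4-benzyl-3-[(2E,6E,10Z)-6-methyl-12-[(triethylsilyl)oxy]-10-[(triethylsilyl)methyl]dodeca-2,6,10-trienoyl]oxazolidin-2-one
Product: 8 (S)-4-benzyl-3-{[(1R,2R,6E)-7-methyl-3-methylidene-2-{[(triethylsilyl)oxy]methyl}cyclonon-6-en-1-yl]acetyl}oxazolidin-2-one (ring substituents trans)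
Conditions: TiCl4 (1.2 equiv), 2,6-di-tert-butyl-4-methylpyridine (0.3 equiv), CH2Cl2, −78 °C, 1 mM (slow addition of 7); aq NaHCO3
Reagents that add atoms: none
Why: Proposed new method: a nine-membered-ring-closing Hosomi–Sakurai conjugate addition in which TiCl4 chelates the imide in its s-cis form, the allylsilane carbon γ to silicon (future C9) attacks the β-carbon (future C1) on the face anti to the benzyl group, loss of the silyl group from the β-silyl cation gives the exocyclic methylene directly, and a transition state with both new ring substituents pseudo-equatorial on the forming (E)-cyclononene gives the trans relationship; the closest known reactions are the intermolecular TiCl4-mediated Sakurai addition to N-enoyl oxazolidinones and intramolecular Sakurai closures of five- to eight-membered rings.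

Step 5
Reactants: 8 (S)-4-benzyl-3-{[(1R,2R,6E)-7-methyl-3-methylidene-2-{[(triethylsilyl)oxy]methyl}cyclonon-6-en-1-yl]acetyl}oxazolidin-2-one
Product: 9 methyl [(1R,2R,6E)-7-methyl-3-methylidene-2-{[(triethylsilyl)oxy]methyl}cyclonon-6-en-1-yl]acetate
Conditions: NaOMe (0.3 equiv), MeOH/THF, 0 °C
Reagents that add atoms: methanol CO
Why: Methanolysis of the N-acyl oxazolidinone (exocyclic acyl cleavage by methoxide) frees the ester needed for enolate chemistry and returns the auxiliary; the ring stereocentres are untouched.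

Step 6
Reactants: 9 methyl [(1R,2R,6E)-7-methyl-3-methylidene-2-{[(triethylsilyl)oxy]methyl}cyclonon-6-en-1-yl]acetate
Product: 11 methyl 2-[(6E)-7-methyl-3-methylidene-2-{[(triethylsilyl)oxy]methyl}cyclonon-6-en-1-yl]propanoate (ring stereocentres as in 9; both epimers at C2 of the propanoate), via lithium ester enolate 10 (not isolated)
Conditions: LiN(iPr)2 (1.1 equiv), THF, −78 °C; then MeI, −78 to −20 °C
Reagents that add atoms: iodomethane CI
Why: Kinetic ester-enolate formation and C-methylation (SN2) installs the future C11 methyl group; the new α-centre forms as a mixture, which does not matter because it is planarised again in step 8.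

Step 7
Reactants: 11 methyl 2-[(6E)-7-methyl-3-methylidene-2-{[(triethylsilyl)oxy]methyl}cyclonon-6-en-1-yl]propanoate
Product: 12 methyl 2-[(6E)-2-(bromomethyl)-7-methyl-3-methylidenecyclonon-6-en-1-yl]propanoate (ring stereocentres as in 9; both epimers)
Conditions: Ph3PBr2 (1.2 equiv), CH2Cl2, 0 °C to rt
Reagents that add atoms: dibromotriphenylphosphorane BrP(Br)(c1ccccc1)(c1ccccc1)c1ccccc1
Why: Direct conversion of a silyl ether into the bromide (alkoxyphosphonium formation, then SN2 by bromide at the primary carbon) under neutral conditions that spare the ester and the alkenes.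

Step 8
Reactants: 12 methyl 2-[(6E)-2-(bromomethyl)-7-methyl-3-methylidenecyclonon-6-en-1-yl]propanoate
Product: 14 methyl (1S,4E,9R,11S)-4,11-dimethyl-8-methylidenebicyclo[7.2.0]undec-4-ene-11-carboxylate, via lithium enolate 13 (not isolated)
Conditions: LiN(iPr)2 (1.2 equiv), THF/DMPU, −78 to 0 °C
Reagents that add atoms: none
Why: 4-exo-tet intramolecular alkylation of the ester enolate (Stork-type cyclobutane closure) forms C10–C11, and A(1,3) strain puts the C1–H bond, not the C1–C2 bond, next to the enolate oxygen substituent in the transition state, so the ester ends up cis to H1 and the methyl cis to C2, which is the (11S) quaternary centre.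

Step 9
Reactants: 14 methyl (1S,4E,9R,11S)-4,11-dimethyl-8-methylidenebicyclo[7.2.0]undec-4-ene-11-carboxylate
Product: 15 (1S,4E,9R,11S)-4,11-dimethyl-8-methylidenebicyclo[7.2.0]undec-4-ene-11-carbaldehyde
Conditions: iBu2AlH (1.1 equiv), CH2Cl2, −78 °C; Rochelle salt work-up
Reagents that add atoms: none
Why: Partial reduction of the hindered α-quaternary ester stops at the stable tetrahedral aluminium hemiacetal, which gives the aldehyde on work-up.

Step 10
Reactants: 15 (1S,4E,9R,11S)-4,11-dimethyl-8-methylidenebicyclo[7.2.0]undec-4-ene-11-carbaldehyde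
Product: 16 (2R)-2-[(1S,4E,9R,11S)-4,11-dimethyl-8-methylidenebicyclo[7.2.0]undec-4-en-11-yl]oxirane
Conditions: Me3S+ I−, KN(SiMe3)2, THF, −10 °C to rt
Reagents that add atoms: trimethylsulfonium iodide C[S+](C)C.[I-]
Why: Corey–Chaykovsky epoxidation in which the ylide adds to the non-enolisable aldehyde in the Felkin–Anh sense (anti to the ring-fusion carbon C1, passing the methyl group), setting C12 with the configuration that becomes (12S) after ring opening.

Step 11
Reactants: 17 prop-2-yn-1-ol
Product: 19 (Z)-3-iodo-2-methylprop-2-en-1-ol, via alkenylmagnesium chelate 18 (not isolated)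
Conditions: MeMgBr (2.5 equiv), CuI (10 mol%), Et2O, −10 °C to rt; then I2, −78 to 0 °C
Reagents that add atoms: methylmagnesium bromide C[Mg]Br; iodine II
Why: Copper-catalysed carbomagnesiation of the propargylic alkoxide (Duboudin reaction) delivers methyl to C2 and magnesium to C3 within a five-membered chelate, and iodinolysis with retention gives the iodide with I cis to CH2OH.

Step 12
Reactants: 16 (2R)-2-[(1S,4E,9R,11S)-4,11-dimethyl-8-methylidenebicyclo[7.2.0]undec-4-en-11-yl]oxirane; 19 (Z)-3-iodo-2-methylprop-2-en-1-ol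
Product: 21 (1S,3Z)-1-[(1S,4E,9R,11S)-4,11-dimethyl-8-methylidenebicyclo[7.2.0]undec-4-en-11-yl]-4-methylpent-3-ene-1,5-diol, via alkenylmagnesium chloride 20 (not isolated)
Conditions: 19 (1.5 equiv), iPrMgCl·LiCl (2.1 equiv per 19), THF, −20 to 0 °C; then CuI (10 mol%), 16, −30 °C to rt; aq NH4Cl
Reagents that add atoms: none
Why: Deprotonation and iodine–magnesium exchange give a configurationally stable alkenylmagnesium reagent that opens the terminal epoxide at its CH2 carbon under copper catalysis (SN2), so C12 is untouched and the (Z)-alkene geometry is carried over.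

Step 13
Reactants: 21 (1S,3Z)-1-[(1S,4E,9R,11S)-4,11-dimethyl-8-methylidenebicyclo[7.2.0]undec-4-en-11-yl]-4-methylpent-3-ene-1,5-diol
Product: 22 (1S,3Z)-1-[(1S,4E,9R,11S)-4,11-dimethyl-8-methylidenebicyclo[7.2.0]undec-4-en-11-yl]-4-methylpent-3-ene-1,5-diyl diacetate
Conditions: Ac2O, DMAP (cat.), pyridine, CH2Cl2, rt
Reagents that add atoms: acetic anhydride CC(=O)OC(C)=O
Why: DMAP-catalysed acylation esterifies both the primary allylic and the hindered secondary hydroxyl group without touching any stereocentre.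

Step 14
Reactants: 22 (1S,3Z)-1-[(1S,4E,9R,11S)-4,11-dimethyl-8-methylidenebicyclo[7.2.0]undec-4-en-11-yl]-4-methylpent-3-ene-1,5-diyl diacetate
Product: 23 target, the (4S,5S)-4,5-epoxide of 22: (1S,3Z)-1-[(1S,4S,5S,9R,11S)-4,5-epoxy-4,11-dimethyl-8-methylidenebicyclo[7.2.0]undecan-11-yl]-4-methylpent-3-ene-1,5-diyl diacetate
Conditions: mCPBA (1.05 equiv), CH2Cl2, −20 °C
Reagents that add atoms: 3-chloroperoxybenzoic acid O=C(OO)c1cccc(Cl)c1
Why: Prilezhaev epoxidation in which the strained endocyclic (E)-trisubstituted alkene reacts far faster than the exocyclic methylene and the acetoxy-deactivated side-chain alkene, and the peracid attacks its exposed outer face as in the conversion of caryophyllene into caryophyllene oxide, giving the (4S,5S)-epoxide (the minor diastereomer is removed by chromatography).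

## Compound list

1 | (2E,6E)-farnesol, (2E,6E)-3,7,11-trimethyldodeca-2,6,10-trien-1-ol | OC/C=C(C)/CC/C=C(C)/CCC=C(C)C | starting material
2 | dilithio dianion of 1 (lithium alkoxide, allyllithium at the former C3 methyl; formed in situ) | [Li]OC/C=C(C[Li])/CC/C=C(C)/CCC=C(C)C | intermediate
3 | triethyl{[(2Z,6E)-7,11-dimethyl-3-[(triethylsilyl)methyl]dodeca-2,6,10-trien-1-yl]oxy}silane | CC[Si](CC)(CC)OC/C=C(C[Si](CC)(CC)CC)/CC/C=C(C)/CCC=C(C)C | intermediate
4 | (S)-4-benzyloxazolidin-2-one | O=C1N[C@@H](Cc2ccccc2)CO1 | starting material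
5 | acryloyl chloride | C=CC(=O)Cl | starting material
6 | (S)-3-acryloyl-4-benzyloxazolidin-2-one | C=CC(=O)N1[C@@H](Cc2ccccc2)COC1=O | intermediate
7 | (S)-4-benzyl-3-[(2E,6E,10Z)-6-methyl-12-[(triethylsilyl)oxy]-10-[(triethylsilyl)methyl]dodeca-2,6,10-trienoyl]oxazolidin-2-one | CC[Si](CC)(CC)OC/C=C(C[Si](CC)(CC)CC)/CC/C=C(C)/CC/C=C/C(=O)N1[C@@H](Cc2ccccc2)COC1=O | intermediate
8 | (S)-4-benzyl-3-{[(1R,2R,6E)-7-methyl-3-methylidene-2-{[(triethylsilyl)oxy]methyl}cyclonon-6-en-1-yl]acetyl}oxazolidin-2-one (ring substituents trans) | C=C1CC/C=C(C)/CC[C@H](CC(=O)N2[C@@H](Cc3ccccc3)COC2=O)[C@H]1CO[Si](CC)(CC)CC | intermediate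
9 | methyl [(1R,2R,6E)-7-methyl-3-methylidene-2-{[(triethylsilyl)oxy]methyl}cyclonon-6-en-1-yl]acetate | C=C1CC/C=C(C)/CC[C@H](CC(=O)OC)[C@H]1CO[Si](CC)(CC)CC | intermediate
10 | lithium enolate of 9 (formed in situ) | C=C1CC/C=C(C)/CC[C@H](C=C(O[Li])OC)[C@H]1CO[Si](CC)(CC)CC | intermediate
11 | methyl 2-[(6E)-7-methyl-3-methylidene-2-{[(triethylsilyl)oxy]methyl}cyclonon-6-en-1-yl]propanoate (ring stereocentres as in 9; both epimers at propanoate C2) | C=C1CC/C=C(C)/CC[C@H](C(C)C(=O)OC)[C@H]1CO[Si](CC)(CC)CC | intermediate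
12 | methyl 2-[(6E)-2-(bromomethyl)-7-methyl-3-methylidenecyclonon-6-en-1-yl]propanoate (ring stereocentres as in 9; both epimers at propanoate C2) | C=C1CC/C=C(C)/CC[C@H](C(C)C(=O)OC)[C@H]1CBr | intermediate
13 | lithium enolate of 12 (formed in situ) | C=C1CC/C=C(C)/CC[C@H](C(C)=C(O[Li])OC)[C@H]1CBr | intermediate
14 | methyl (1S,4E,9R,11S)-4,11-dimethyl-8-methylidenebicyclo[7.2.0]undec-4-ene-11-carboxylate | C=C1CC/C=C(C)/CC[C@H]2[C@H]1C[C@]2(C)C(=O)OC | intermediate
15 | (1S,4E,9R,11S)-4,11-dimethyl-8-methylidenebicyclo[7.2.0]undec-4-ene-11-carbaldehyde | C=C1CC/C=C(C)/CC[C@H]2[C@H]1C[C@]2(C)C=O | intermediate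
16 | (2R)-2-[(1S,4E,9R,11S)-4,11-dimethyl-8-methylidenebicyclo[7.2.0]undec-4-en-11-yl]oxirane | C=C1CC/C=C(C)/CC[C@H]2[C@H]1C[C@]2(C)[C@H]3OC3 | intermediate
17 | prop-2-yn-1-ol (propargyl alcohol) | C#CCO | starting material
18 | (Z)-alkenylmagnesium chelate, bromomagnesium (Z)-3-(bromomagnesio)-2-methylprop-2-en-1-olate (formed in situ) | Br[Mg]/C=C(/C)CO[Mg]Br | intermediate
19 | (Z)-3-iodo-2-methylprop-2-en-1-ol | I/C=C(/C)CO | intermediate
20 | chloromagnesium (Z)-3-(chloromagnesio)-2-methylprop-2-en-1-olate (formed in situ) | Cl[Mg]/C=C(/C)CO[Mg]Cl | intermediate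
21 | (1S,3Z)-1-[(1S,4E,9R,11S)-4,11-dimethyl-8-methylidenebicyclo[7.2.0]undec-4-en-11-yl]-4-methylpent-3-ene-1,5-diol | C=C1CC/C=C(C)/CC[C@H]2[C@H]1C[C@]2(C)[C@H](C/C=C(/C)CO)O | intermediate
22 | (1S,3Z)-1-[(1S,4E,9R,11S)-4,11-dimethyl-8-methylidenebicyclo[7.2.0]undec-4-en-11-yl]-4-methylpent-3-ene-1,5-diyl diacetate | C=C1CC/C=C(C)/CC[C@H]2[C@H]1C[C@]2(C)[C@H](C/C=C(/C)COC(C)=O)OC(C)=O | intermediate
23 | (1S,3Z)-1-[(1S,4S,5S,9R,11S)-4,5-epoxy-4,11-dimethyl-8-methylidenebicyclo[7.2.0]undecan-11-yl]-4-methylpent-3-ene-1,5-diyl diacetate (CNP0256343.1) | C=C1CC[C@@H]2O[C@@]2(C)CC[C@H]2[C@H]1C[C@]2(C)[C@H](C/C=C(/C)COC(C)=O)OC(C)=O | target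

## Step count and risks

Total steps: 14. Longest linear sequence: 12 (steps 1, 3–10, 12–14, from 1 to 23); steps 2 and 11 make the two side components 6 and 19.

Steps most likely to fail:

**Step 4 (nine-membered ring by Sakurai closure).** Medium-ring closure competes with oligomerisation and protodesilylation, and the trans relationship rests on a transition-state argument. The fallback sets out from 1 and comes back at 8, replacing the silicon donor by a tin donor that is several orders of magnitude more nucleophilic, so that TiCl4 is no longer needed. Dianion 2 is quenched with Bu3SnCl and worked up with water to give (2Z,6E)-7,11-dimethyl-3-[(tributylstannyl)methyl]dodeca-2,6,10-trien-1-ol F1. Et3SiCl/imidazole in CH2Cl2 gives its triethylsilyl ether F2. Cross-metathesis with 6 as in step 3 gives the stannyl enoyl imide F3. F3 is closed with the mild chelating Lewis acid MgBr2·OEt2 (or Me2AlCl) in CH2Cl2 at −78 to −40 °C under high dilution to give 8, from which the route continues unchanged.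

**Step 8 (four-membered ring and C11 quaternary centre).** The 4-exo-tet closure is slow, and elimination of HBr or a poor C11 ratio would erode it. The fallback sets out from 8 and comes back at 15, running the same bond formation through an amide enolate, which is more nucleophilic, carries a bulkier group to reinforce the A(1,3) bias, and can be reduced straight to the aldehyde. Me3Al/MeONHMe·HCl converts 8 into the Weinreb amide F4 (the auxiliary is released). LiN(iPr)2 then MeI gives the α-methyl amide F5. Ph3PBr2 gives the bromide F6. LiN(iPr)2 in THF/DMPU closes the ring to the bicyclic Weinreb amide F7. LiAlH4 at 0 °C reduces F7 to aldehyde 15, so steps 5–9 are bypassed.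

**Step 10 (C12 configuration).** Felkin–Anh control by a quaternary centre whose three substituents differ only modestly may give a low ratio. The fallback sets out from 14 and comes back at 16, replacing substrate control by reagent control. ICH2Cl/MeLi·LiBr at −78 °C (chloromethyllithium) converts ester 14 into the chloromethyl ketone F8. Reduction with (R)-2-methyl-CBS-oxazaborolidine (10 mol%) and BH3·SMe2, which treats the quaternary carbon as the large group, gives the (1R)-chlorohydrin F9. K2CO3 in MeOH closes F9 to oxirane 16.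

Further compounds
F1 | step 4 | (2Z,6E)-7,11-dimethyl-3-[(tributylstannyl)methyl]dodeca-2,6,10-trien-1-ol | OC/C=C(C[Sn](CCCC)(CCCC)CCCC)/CC/C=C(C)/CCC=C(C)C
F2 | step 4 | triethyl{[(2Z,6E)-7,11-dimethyl-3-[(tributylstannyl)methyl]dodeca-2,6,10-trien-1-yl]oxy}silane | CC[Si](CC)(CC)OC/C=C(C[Sn](CCCC)(CCCC)CCCC)/CC/C=C(C)/CCC=C(C)C
F3 | step 4 | (S)-4-benzyl-3-[(2E,6E,10Z)-6-methyl-12-[(triethylsilyl)oxy]-10-[(tributylstannyl)methyl]dodeca-2,6,10-trienoyl]oxazolidin-2-one | CC[Si](CC)(CC)OC/C=C(C[Sn](CCCC)(CCCC)CCCC)/CC/C=C(C)/CC/C=C/C(=O)N1[C@@H](Cc2ccccc2)COC1=O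
F4 | step 8 | N-methoxy-N-methyl-2-[(1R,2R,6E)-7-methyl-3-methylidene-2-{[(triethylsilyl)oxy]methyl}cyclonon-6-en-1-yl]acetamide | C=C1CC/C=C(C)/CC[C@H](CC(=O)N(C)OC)[C@H]1CO[Si](CC)(CC)CC
F5 | step 8 | N-methoxy-N-methyl-2-[(6E)-7-methyl-3-methylidene-2-{[(triethylsilyl)oxy]methyl}cyclonon-6-en-1-yl]propanamide (ring stereocentres as in F4; both epimers at propanamide C2) | C=C1CC/C=C(C)/CC[C@H](C(C)C(=O)N(C)OC)[C@H]1CO[Si](CC)(CC)CC
F6 | step 8 | 2-[(6E)-2-(bromomethyl)-7-methyl-3-methylidenecyclonon-6-en-1-yl]-N-methoxy-N-methylpropanamide (ring stereocentres as in F4; both epimers at propanamide C2) | C=C1CC/C=C(C)/CC[C@H](C(C)C(=O)N(C)OC)[C@H]1CBr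
F7 | step 8 | (1S,4E,9R,11S)-N-methoxy-N,4,11-trimethyl-8-methylidenebicyclo[7.2.0]undec-4-ene-11-carboxamide | C=C1CC/C=C(C)/CC[C@H]2[C@H]1C[C@]2(C)C(=O)N(C)OC
F8 | step 10 | 2-chloro-1-[(1S,4E,9R,11S)-4,11-dimethyl-8-methylidenebicyclo[7.2.0]undec-4-en-11-yl]ethan-1-one | C=C1CC/C=C(C)/CC[C@H]2[C@H]1C[C@]2(C)C(=O)CCl
F9 | step 10 | (1R)-2-chloro-1-[(1S,4E,9R,11S)-4,11-dimethyl-8-methylidenebicyclo[7.2.0]undec-4-en-11-yl]ethan-1-ol | C=C1CC/C=C(C)/CC[C@H]2[C@H]1C[C@]2(C)[C@H](CCl)O
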